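The CH(Ph) carbon on C6 of ring A lies between the C5 and C7 oxygens, so it is treated as the exocyclic carbon of an ortho-quinone methide. The disconnection is therefore the bond between the stereocentre and its CH2, not the usual aryl–CH bond. A racemic α-sulfonylbenzyl acylphloroglucinol is funnelled through this planar intermediate by a squaramide-catalysed formal [4+2] annulation with Meldrum's acid. In one operation the step erases the racemic centre, sets the lone stereocentre as R, forms the C–CH2 bond and closes a dihydrocoumarin lactone on the future O5. That lactone then forces the pyranone to close on the other phenol, which fixes attachment at C6 and not C8.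

Key step: step 3

Assumptions: the target stereocentre is (R) (CIP order flavonyl > phenyl > CH2CO2H > H), and this descriptor holds for every chiral compound of the route. The squaramide meant in step 3 is the one that gives the (4R)-lactone. Compounds 1, 2, 4, 5, 7, 12 and 16 are taken as commercial.

Step 1
Reactants: 1 2,4,6-trihydroxyacetophenone; 2 benzyl bromide
Product: 3 1-[4-(benzyloxy)-2,6-dihydroxyphenyl]ethan-1-one
Conditions: BnBr (1.0 equiv), K2CO3 (1.1 equiv), DMF, 0 °C to rt
Reagents that add atoms: benzyl bromide, BrCc1ccccc1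
Why: Williamson etherification at the 4-OH, the most acidic and least hindered phenol (the 2- and 6-OH flank the acetyl group and are hydrogen-bonded to it), so mono-O-benzylation should give a symmetric product in which C3 and C5 are equivalent.

Step 2
Reactants: 3 1-[4-(benzyloxy)-2,6-dihydroxyphenyl]ethan-1-one; 4 benzaldehyde; 5 sodium p-toluenesulfinate
Product: 6 rac-1-{4-(benzyloxy)-2,6-dihydroxy-3-[(4-methylbenzenesulfonyl)(phenyl)methyl]phenyl}ethan-1-one
Conditions: PhCHO (1.05 equiv), TolSO2Na (2.5 equiv), HCO2H–H2O, rt to 40 °C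
Reagents that add atoms: benzaldehyde, O=Cc1ccccc1; sodium p-toluenesulfinate, Cc1ccc(cc1)S(=O)[O-].[Na+]
Why: Three-component Mannich-type α-sulfonylalkylation of an electron-rich phenol (acid-promoted hydroxyalkylation at the free ring carbon, ionisation to the quinone methide and capture by excess sulfinic acid), giving a racemic centre that step 3 erases, so no stereocontrol is needed here.

Step 3
Reactants: 6 rac-1-{4-(benzyloxy)-2,6-dihydroxy-3-[(4-methylbenzenesulfonyl)(phenyl)methyl]phenyl}ethan-1-one; 7 Meldrum's acid (2,2-dimethyl-1,3-dioxane-4,6-dione)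
Product: 11 (4R)-8-acetyl-5-(benzyloxy)-7-hydroxy-4-phenyl-3,4-dihydro-2H-chromen-2-one, via ortho-quinone methide 8 (not isolated), via Meldrum's acid adduct 9 (not isolated), via lactone acid 10 (not isolated)
Conditions: quinidine- or quinine-derived 3,5-(CF3)2C6H3-squaramide (10 mol %, the pseudoenantiomer that furnishes 11), 5% aq NaHCO3, CH2Cl2, 0 °C; then organic phase, TsOH·H2O (10 mol %), toluene, 100 °C
Reagents that add atoms: Meldrum's acid, CC1(C)OC(=O)CC(=O)O1
Why: Mild base triggers 1,4-elimination of sulfinate from both enantiomers of 6 to the same planar quinone methide 8 (drawn as its ortho tautomer), whose C2=O/acetyl C=O pair is bound by the squaramide NH groups while the protonated quinuclidine delivers the Meldrum's acid enolate to one face of the benzylidene carbon to give 9. The rearomatised 2-OH then attacks a Meldrum's carbonyl in a 6-exo-trig acyl substitution with loss of acetone, and acid 10 decarboxylates on heating; the acidic second stage also suppresses retro-Michael erosion of 9. The closest known reaction type is the cinchona squaramide-catalysed conjugate addition of Meldrum's acid to ortho-quinone methides generated in situ from 2-(1-arylsulfonylalkyl)phenols under biphasic base, a formal [4+2] route to 4-aryl-3,4-dihydrocoumarins. The C4 stereocentre (R) is set under catalyst control in the C–C bond-forming step, the flanking 4-benzyloxy group holding 8 in the benzylidene geometry with phenyl on the carbonyl side. The step needs enantiofacial selectivity over uncatalysed addition, which the low stationary concentration of 8 in the biphasic medium should secure, and site selectivity in lactonisation, which the substrate secures because O4 is benzylated and O6 is para, so only O2 can close the ring.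

Step 4
Reactants: 11 (4R)-8-acetyl-5-(benzyloxy)-7-hydroxy-4-phenyl-3,4-dihydro-2H-chromen-2-one; 12 4-(benzyloxy)benzaldehyde
Product: 13 (4R)-5-(benzyloxy)-8-{(2E)-3-[4-(benzyloxy)phenyl]prop-2-enoyl}-7-hydroxy-4-phenyl-3,4-dihydro-2H-chromen-2-one
Conditions: BF3·OEt2 (0.5 equiv), 1,4-dioxane, rt
Reagents that add atoms: 4-(benzyloxy)benzaldehyde, O=Cc1ccc(OCc2ccccc2)cc1
Why: Lewis acid-promoted Claisen–Schmidt condensation via the boron chelate of the ortho-hydroxyacetophenone, run without base or nucleophilic solvent so that the aryl lactone should stay closed and the remote C4 stereocentre is untouched; any flavanone formed by early oxa-Michael closure converges on 15 in step 5.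

Step 5
Reactants: 13 (4R)-5-(benzyloxy)-8-{(2E)-3-[4-(benzyloxy)phenyl]prop-2-enoyl}-7-hydroxy-4-phenyl-3,4-dihydro-2H-chromen-2-one
Product: 15 (4R)-5-(benzyloxy)-8-[4-(benzyloxy)phenyl]-4-phenyl-3,4-dihydro-2H,10H-pyrano[2,3-f]chromene-2,10-dione, via flavanone lactone 14 (not isolated)
Conditions: I2 (10 mol %), DMSO, 120 °C
Reagents that add atoms: none
Why: Iodine/DMSO oxidative cyclisation of a 2'-hydroxychalcone (6-endo-trig oxa-Michael closure to flavanone 14, α-iodination and loss of HI, DMSO re-oxidising HI to iodine), which can only use the 7-OH because the other ortho oxygen is locked in the lactone, so the pyranone forms with the side chain at flavone C6.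

Step 6
Reactants: 15 (4R)-5-(benzyloxy)-8-[4-(benzyloxy)phenyl]-4-phenyl-3,4-dihydro-2H,10H-pyrano[2,3-f]chromene-2,10-dione; 16 lithium hydroxide
Product: 17 (3R)-3-{7-(benzyloxy)-2-[4-(benzyloxy)phenyl]-5-hydroxy-4-oxo-4H-chromen-6-yl}-3-phenylpropanoic acid
Conditions: LiOH (3 equiv), THF–H2O, 0 °C; then 1 M HCl to pH 4, 0 °C
Reagents that add atoms: lithium hydroxide, [Li+].[OH-]
Why: Saponification of the activated aryl lactone at 0 °C, expected to be far faster than hydroxide attack on the chromone; the stereocentre is β to the carbonyl and cannot epimerise, and the acid should not relactonise because the 5-OH is chelated to C4=O and O7 is benzylated.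

Step 7
Reactants: 17 (3R)-3-{7-(benzyloxy)-2-[4-(benzyloxy)phenyl]-5-hydroxy-4-oxo-4H-chromen-6-yl}-3-phenylpropanoic acid
Product: 18 (3R)-3-[5,7-dihydroxy-2-(4-hydroxyphenyl)-4-oxo-4H-chromen-6-yl]-3-phenylpropanoic acid
Conditions: H2 (1 atm), 10% Pd/C, THF–MeOH, rt
Reagents that add atoms: none
Why: Heterogeneous hydrogenolysis of both benzyl ethers under neutral conditions at 1 atm, which should spare the flavone C2=C3 bond and the benzylic C–C bonds and free the triphenol acid without acid that could lactonise it.

Compound list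
1 | 2,4,6-trihydroxyacetophenone | CC(=O)c1c(O)cc(O)cc1O | starting material
2 | benzyl bromide | BrCc1ccccc1 | starting material
3 | 1-[4-(benzyloxy)-2,6-dihydroxyphenyl]ethan-1-one | CC(=O)c1c(O)cc(OCc2ccccc2)cc1O | intermediate
4 | benzaldehyde | O=Cc1ccccc1 | starting material
5 | sodium p-toluenesulfinate | Cc1ccc(cc1)S(=O)[O-].[Na+] | starting material
6 | rac-1-{4-(benzyloxy)-2,6-dihydroxy-3-[(4-methylbenzenesulfonyl)(phenyl)methyl]phenyl}ethan-1-one (racemic) | CC(=O)c1c(O)cc(OCc2ccccc2)c(C(c2ccccc2)S(=O)(=O)c2ccc(C)cc2)c1O | intermediate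
7 | Meldrum's acid (2,2-dimethyl-1,3-dioxane-4,6-dione) | CC1(C)OC(=O)CC(=O)O1 | starting material
8 | 6-acetyl-3-(benzyloxy)-2-benzylidene-5-hydroxycyclohexa-3,5-dien-1-one (ortho-quinone methide, not isolated) | CC(=O)C1=C(O)C=C(OCc2ccccc2)C(=Cc2ccccc2)C1=O | intermediate
9 | 5-{(R)-[3-acetyl-6-(benzyloxy)-2,4-dihydroxyphenyl](phenyl)methyl}-2,2-dimethyl-1,3-dioxane-4,6-dione (not isolated) | CC1(C)OC(=O)C(C(=O)O1)[C@H](c1ccccc1)c1c(OCc2ccccc2)cc(O)c(C(C)=O)c1O | intermediate
10 | (4R)-8-acetyl-5-(benzyloxy)-7-hydroxy-2-oxo-4-phenyl-3,4-dihydro-2H-chromene-3-carboxylic acid (C3 epimers, not isolated) | OC(=O)C1C(=O)Oc2c(C(C)=O)c(O)cc(OCc3ccccc3)c2[C@H]1c1ccccc1 | intermediate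
11 | (4R)-8-acetyl-5-(benzyloxy)-7-hydroxy-4-phenyl-3,4-dihydro-2H-chromen-2-one | O=C1C[C@H](c2ccccc2)c2c(OCc3ccccc3)cc(O)c(C(C)=O)c2O1 | intermediate
12 | 4-(benzyloxy)benzaldehyde | O=Cc1ccc(OCc2ccccc2)cc1 | starting material
13 | (4R)-5-(benzyloxy)-8-{(2E)-3-[4-(benzyloxy)phenyl]prop-2-enoyl}-7-hydroxy-4-phenyl-3,4-dihydro-2H-chromen-2-one | O=C1C[C@H](c2ccccc2)c2c(OCc3ccccc3)cc(O)c(C(=O)/C=C/c3ccc(OCc4ccccc4)cc3)c2O1 | intermediate
14 | (4R)-5-(benzyloxy)-8-[4-(benzyloxy)phenyl]-4-phenyl-3,4,8,9-tetrahydro-2H,10H-pyrano[2,3-f]chromene-2,10-dione (C8 epimers, not isolated) | O=C1C[C@H](c2ccccc2)c2c(OCc3ccccc3)cc3OC(c4ccc(OCc5ccccc5)cc4)CC(=O)c3c2O1 | intermediate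
15 | (4R)-5-(benzyloxy)-8-[4-(benzyloxy)phenyl]-4-phenyl-3,4-dihydro-2H,10H-pyrano[2,3-f]chromene-2,10-dione | O=C1C[C@H](c2ccccc2)c2c(OCc3ccccc3)cc3oc(-c4ccc(OCc5ccccc5)cc4)cc(=O)c3c2O1 | intermediate
16 | lithium hydroxide | [Li+].[OH-] | starting material
17 | (3R)-3-{7-(benzyloxy)-2-[4-(benzyloxy)phenyl]-5-hydroxy-4-oxo-4H-chromen-6-yl}-3-phenylpropanoic acid | O=C(O)C[C@H](c1ccccc1)c1c(OCc2ccccc2)cc2oc(-c3ccc(OCc4ccccc4)cc3)cc(=O)c2c1O | intermediate
18 | (3R)-3-[5,7-dihydroxy-2-(4-hydroxyphenyl)-4-oxo-4H-chromen-6-yl]-3-phenylpropanoic acid | O=C(O)C[C@H](c1ccccc1)c1c(O)cc2oc(-c3ccc(O)cc3)cc(=O)c2c1O | target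

Total step count: 7
Longest linear sequence: 7 steps (1 to 18; the route is fully linear)

Steps most likely to fail

Step 3 (key step). The risk is loss of enantiocontrol: the acidic 6-OH can deprotonate the quinone methide to a less electrophilic anion that reacts outside the catalyst pocket, or uncatalysed addition at the aqueous interface can compete, and the facial sense may be poorly discriminated for this hexasubstituted ring. The fallback gives up the quinone methide and sets C4 by conjugate arylation. It sets out from 3: Pd(OAc)2-catalysed alkyne hydroarylation/lactonisation with ethyl propiolate in TFA–CH2Cl2 (Pechmann-type coumarin synthesis, where again only O2 can lactonise) should give 8-acetyl-5-(benzyloxy)-7-hydroxy-2H-chromen-2-one F1. A Rh(I)/SEGPHOS-catalysed asymmetric 1,4-addition of phenylboronic acid (Hayashi–Miyaura reaction, dioxane–H2O, 60 °C, ligand enantiomer chosen for 4R) then comes back to the route at 11.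

Step 2. The risk is capture of the transient quinone methide by a second molecule of 3 (diarylmethane formation) or a second sulfonylalkylation at C5, instead of trapping by sulfinate. The fallback replaces the free quinone methide by an iminium electrophile. It sets out from 3: a Betti reaction with benzaldehyde and morpholine in EtOH should give rac-1-{4-(benzyloxy)-2,6-dihydroxy-3-[morpholin-4-yl(phenyl)methyl]phenyl}ethan-1-one F2. Acid-mediated amine/sulfinate exchange (TolSO2Na, HCO2H, rt) then comes back to the route at 6.

Step 4. The risk is a stalled condensation, because the chelated, doubly ortho-substituted ketone enolises poorly, or opening of the aryl lactone under the Lewis acid, which would remove the regiochemical lock. The fallback accepts lactone opening and rebuilds the lactone afterwards. It sets out from 11: a conventional Claisen–Schmidt condensation with 12 under aqueous KOH/EtOH, followed by acidification, should give (3R)-3-{6-(benzyloxy)-3-[(2E)-3-[4-(benzyloxy)phenyl]prop-2-enoyl]-2,4-dihydroxyphenyl}-3-phenylpropanoic acid F3. Dehydrative relactonisation (TsOH cat., toluene, Dean–Stark) can only engage the phenol next to the side chain, and since chalcone/flavanone interconversion is reversible under acid the material should funnel to the lactone and come back to the route at 13.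

Further compounds
F1 | step 3 | 8-acetyl-5-(benzyloxy)-7-hydroxy-2H-chromen-2-one | CC(=O)c1c(O)cc(OCc2ccccc2)c2ccc(=O)oc12
F2 | step 2 | rac-1-{4-(benzyloxy)-2,6-dihydroxy-3-[morpholin-4-yl(phenyl)methyl]phenyl}ethan-1-one | CC(=O)c1c(O)cc(OCc2ccccc2)c(C(c2ccccc2)N2CCOCC2)c1O
F3 | step 4 | (3R)-3-{6-(benzyloxy)-3-[(2E)-3-[4-(benzyloxy)phenyl]prop-2-enoyl]-2,4-dihydroxyphenyl}-3-phenylpropanoic acid | O=C(O)C[C@H](c1ccccc1)c1c(OCc2ccccc2)cc(O)c(C(=O)/C=C/c2ccc(OCc3ccccc3)cc2)c1O
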